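The plan avoids coupling two arenes across the crowded C6–C8' axis. Ring B (C4a', C5', C6', C7', C8', C8a') is instead grown on a finished 4,7-dimethoxy-5-methylcoumarin. The feature exploited is the resorcylate pattern of ring B: oxygen on C7' and C8a', methyl on C5', and the carboxyl-level carbon C4' on C4a'. One [4+2] cycloaddition with aromatising loss of methanol forges C5'–C6' and C4a'–C8a', closes ring B, and leaves a salicylate ready for the second pyranone. The precursor is a 1,3-dimethoxy-1-silyloxybutadiene whose C2, the future C8', already carries coumarin C6. Bromine is set at the benzoate stage, so C6 is unambiguous.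

Key step: step 8

Numbering and assumption: unprimed locants and ring A belong to the 6-linked coumarin, primed locants and ring B to the 8'-linked one; the SMILES gives no descriptor for the C6–C8' axis, so the racemate is the goal, and the alkene geometries drawn for 12, 13 and 14 are the expected ones and vanish in step 8.

Step 1
Reactants: 1 methyl 2,4-dihydroxy-6-methylbenzoate (methyl orsellinate)
Product: 2 methyl 3-bromo-4,6-dihydroxy-2-methylbenzoate
Conditions: NBS (1.0 equiv), MeCN, −10 °C to rt
Reagents that add atoms: N-bromosuccinimide, O=C1CCC(=O)N1Br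
Why: Electrophilic aromatic bromination: 2,4-dihydroxybenzoates take up bromine para to the chelated hydroxyl and ortho to the free one rather than between the two oxygens, and since no pyranone exists yet the very nucleophilic coumarin C3 cannot compete, so bromine should mark the future C6.

Step 2
Reactants: 2 methyl 3-bromo-4,6-dihydroxy-2-methylbenzoate
Product: 3 methyl 3-bromo-6-hydroxy-4-methoxy-2-methylbenzoate
Conditions: MeI (1.1 equiv), K2CO3 (1.1 equiv), acetone, rt to 40 °C
Reagents that add atoms: iodomethane, CI
Why: Williamson etherification: the hydroxyl next to the ester is held in an intramolecular hydrogen bond and is much less acidic and nucleophilic, so one equivalent of base and MeI should methylate only the 4-OH (future C7–OMe).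

Step 3
Reactants: 3 methyl 3-bromo-6-hydroxy-4-methoxy-2-methylbenzoate; 4 (triphenylphosphoranylidene)ketene, Ph3P=C=C=O
Product: 6 6-bromo-4,7-dimethoxy-5-methyl-2H-chromen-2-one, via acyl ylide ester 5 (not isolated)
Conditions: 4 (1.2 equiv), dry toluene, reflux, Ar
Reagents that add atoms: none
Why: Addition of the phenol O–H across the cumulated ylide gives stabilised ylide 5, whose intramolecular Wittig olefination of the adjacent ester carbonyl is the known domino route from salicylic esters to 4-alkoxycoumarins; the ester methoxy group becomes C4–OMe and the neutral medium leaves the aryl bromide untouched.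

Step 4
Reactants: 6 6-bromo-4,7-dimethoxy-5-methyl-2H-chromen-2-one; 7 methyl bromoacetate
Product: 9 methyl 2-(4,7-dimethoxy-5-methyl-2-oxo-2H-chromen-6-yl)acetate, via zinc enolate 8 (not isolated)
Conditions: 7 (2 equiv), Zn dust, Me3SiCl (5 mol %), THF, 40 °C; then 6, Pd2(dba)3 (2.5 mol %), XPhos (10 mol %), THF, 65 °C
Reagents that add atoms: none
Why: Negishi-type cross-coupling of a Reformatsky reagent (palladium-catalysed ester α-arylation under near-neutral conditions): bulky electron-rich biaryl phosphines are the ligand class that carries doubly ortho-flanked aryl bromides through the cycle, the small CH2 nucleophile adds little strain, and the mild zinc enolate does not touch the lactone.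

Step 5
Reactants: 9 methyl 2-(4,7-dimethoxy-5-methyl-2-oxo-2H-chromen-6-yl)acetate
Product: 11 methyl 2-(4,7-dimethoxy-5-methyl-2-oxo-2H-chromen-6-yl)-3-oxobutanoate (racemic, enolisable), via lithium enolate 10 (not isolated)
Conditions: LiN(SiMe3)2 (2.2 equiv), THF, −78 °C; AcCl (1.2 equiv), −78 to −20 °C; aq NH4Cl
Reagents that add atoms: acetyl chloride, CC(=O)Cl
Why: Crossed Claisen-type C-acylation of a preformed lithium ester enolate with an acid chloride: the benzylic CH2 of 9 is by far its most acidic site, the extra base covers the higher acidity of the β-keto ester formed, and the lactone, a vinylogous carbonate, is inert to the hindered amide at −78 °C.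

Step 6
Reactants: 11 methyl 2-(4,7-dimethoxy-5-methyl-2-oxo-2H-chromen-6-yl)-3-oxobutanoate
Product: 12 methyl (2E)-2-(4,7-dimethoxy-5-methyl-2-oxo-2H-chromen-6-yl)-3-methoxybut-2-enoate
Conditions: Me2SO4 (1.3 equiv), K2CO3 (1.5 equiv), DMF, 0 °C to rt
Reagents that add atoms: dimethyl sulfate, COS(=O)(=O)OC
Why: O-Alkylation of a β-keto ester enolate with a hard electrophile in a dipolar aprotic solvent, the usual way from 2-aryl-3-oxo esters to β-methoxy enoates: C-methylation would have to build a quaternary carbon beside the 2,6-disubstituted aryl ring and is therefore disfavoured, and either alkene isomer serves in step 7.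

Step 7
Reactants: 12 methyl (2E)-2-(4,7-dimethoxy-5-methyl-2-oxo-2H-chromen-6-yl)-3-methoxybut-2-enoate
Product: 14 6-[(1Z)-1,3-dimethoxy-1-(trimethylsilyloxy)buta-1,3-dien-2-yl]-4,7-dimethoxy-5-methyl-2H-chromen-2-one (used crude), via lithium dienolate 13 (not isolated)
Conditions: LiN(iPr)2 (1.1 equiv), THF, −78 °C; Me3SiCl (1.4 equiv), −78 to 0 °C; evaporate, dry toluene, filter under Ar
Reagents that add atoms: chlorotrimethylsilane, C[Si](C)(C)Cl
Why: γ-Deprotonation of a β-alkoxy enoate and O-silylation of the extended enolate is the standard entry to vinylketene silyl acetals: 12 has no α-hydrogen, its allylic methyl lies syn to the ester carbonyl that guides the amide base, and a slight excess of hindered base at −78 °C should spare the lactone.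

Step 8
Reactants: 14 6-[(1Z)-1,3-dimethoxy-1-(trimethylsilyloxy)buta-1,3-dien-2-yl]-4,7-dimethoxy-5-methyl-2H-chromen-2-one; 15 methyl but-2-ynoate
Product: 18 methyl 3-(4,7-dimethoxy-5-methyl-2-oxo-2H-chromen-6-yl)-2-hydroxy-4-methoxy-6-methylbenzoate, via cyclohexadiene adduct 16 (not isolated), via aryl silyl ether 17 (not isolated)
Conditions: 15 (8 equiv), N,O-bis(trimethylsilyl)acetamide (1.5 equiv), toluene, sealed tube, 130 °C; then 1 M HCl, THF, rt
Reagents that add atoms: none
Why: A thermal [4+2] cycloaddition in which bonding runs ahead at the electron-rich CH2 end of 14 (future C6') towards the methyl-bearing alkyne carbon of 15 (C5') and lags between the ketene-acetal carbon (C8a') and the ester-bearing alkyne carbon (C4a') should give 1,4-cyclohexadiene 16, which expels methanol across the ring to give silyl ether 17 and is desilylated to 18 by the acid work-up. The closest known reaction type is the Diels–Alder/aromatisation of 1,1,3-trioxygenated butadienes (vinylketene acetals) with acetylenic esters to resorcylates, here carried over to a diene whose C2 bears a 2,6-disubstituted aryl group. Ring B is closed in an intermolecular 4+2 mode, four carbons from the diene and two from the alkyne, and no other ring is formed. The only new stereocentre, the acetal carbon of 16, is lost on aromatisation, and the C6–C8' axis arises without control as the racemate. The step needs a single orientation of addition, and the push–pull match secures it: three oxygen donors put the largest HOMO coefficient on the CH2 terminus and the ester puts the largest LUMO coefficient on the β-carbon of 15, while the lactone C3=C4 bond of 14, a vinylogous carbonate, is too electron-rich to act as dienophile. N,O-Bis(trimethylsilyl)acetamide traps the liberated methanol, which would otherwise protonate unreacted 14, and the rod-shaped dienophile asks for little room beside the orthogonal ring A.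

Step 9
Reactants: 18 methyl 3-(4,7-dimethoxy-5-methyl-2-oxo-2H-chromen-6-yl)-2-hydroxy-4-methoxy-6-methylbenzoate; 4 (triphenylphosphoranylidene)ketene, Ph3P=C=C=O
Product: 20 4,4',7,7'-tetramethoxy-5,5'-dimethyl-6,8'-bicoumarin (racemic), via acyl ylide ester 19 (not isolated)
Conditions: 4 (1.3 equiv), dry xylene, 140 °C, Ar
Reagents that add atoms: none
Why: The same domino O–H addition/intramolecular Wittig olefination rehearsed in step 3: phenol 18 gives ylide 19, six-membered closure onto the ester carbonyl turns C4' with its methoxy group into the enol ether of the second pyranone, and the neutral conditions spare the first lactone.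

Compound list
1 | methyl 2,4-dihydroxy-6-methylbenzoate (methyl orsellinate) | COC(=O)c1c(C)cc(O)cc1O | starting material
2 | methyl 3-bromo-4,6-dihydroxy-2-methylbenzoate | COC(=O)c1c(C)c(Br)c(O)cc1O | intermediate
3 | methyl 3-bromo-6-hydroxy-4-methoxy-2-methylbenzoate | COC(=O)c1c(C)c(Br)c(OC)cc1O | intermediate
4 | (triphenylphosphoranylidene)ketene | O=C=C=P(c1ccccc1)(c1ccccc1)c1ccccc1 | starting material
5 | methyl 3-bromo-4-methoxy-2-methyl-6-[(triphenylphosphoranylidene)acetoxy]benzoate | COC(=O)c1c(C)c(Br)c(OC)cc1OC(=O)C=P(c1ccccc1)(c1ccccc1)c1ccccc1 | intermediate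
6 | 6-bromo-4,7-dimethoxy-5-methyl-2H-chromen-2-one | COc1cc2oc(=O)cc(OC)c2c(C)c1Br | intermediate
7 | methyl bromoacetate | COC(=O)CBr | starting material
8 | bromo(2-methoxy-2-oxoethyl)zinc | COC(=O)C[Zn]Br | intermediate
9 | methyl 2-(4,7-dimethoxy-5-methyl-2-oxo-2H-chromen-6-yl)acetate | COC(=O)Cc1c(C)c2c(OC)cc(=O)oc2cc1OC | intermediate
10 | lithium enolate of 9 (geometry immaterial) | COC(O[Li])=Cc1c(C)c2c(OC)cc(=O)oc2cc1OC | intermediate
11 | methyl 2-(4,7-dimethoxy-5-methyl-2-oxo-2H-chromen-6-yl)-3-oxobutanoate (racemic, enolisable) | COC(=O)C(C(C)=O)c1c(C)c2c(OC)cc(=O)oc2cc1OC | intermediate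
12 | methyl (2E)-2-(4,7-dimethoxy-5-methyl-2-oxo-2H-chromen-6-yl)-3-methoxybut-2-enoate | C/C(OC)=C(\C(=O)OC)c1c(C)c2c(OC)cc(=O)oc2cc1OC | intermediate
13 | lithium dienolate of 12 | C=C(OC)/C(c1c(C)c2c(OC)cc(=O)oc2cc1OC)=C(/OC)O[Li] | intermediate
14 | 6-[(1Z)-1,3-dimethoxy-1-(trimethylsilyloxy)buta-1,3-dien-2-yl]-4,7-dimethoxy-5-methyl-2H-chromen-2-one | C=C(OC)/C(c1c(C)c2c(OC)cc(=O)oc2cc1OC)=C(/OC)O[Si](C)(C)C | intermediate
15 | methyl but-2-ynoate | CC#CC(=O)OC | starting material
16 | methyl 5-(4,7-dimethoxy-5-methyl-2-oxo-2H-chromen-6-yl)-4,6-dimethoxy-2-methyl-6-(trimethylsilyloxy)cyclohexa-1,4-diene-1-carboxylate (racemic) | COC(=O)C1=C(C)CC(OC)=C(c2c(C)c3c(OC)cc(=O)oc3cc2OC)C1(OC)O[Si](C)(C)C | intermediate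
17 | methyl 3-(4,7-dimethoxy-5-methyl-2-oxo-2H-chromen-6-yl)-4-methoxy-6-methyl-2-(trimethylsilyloxy)benzoate | COC(=O)c1c(C)cc(OC)c(-c2c(C)c3c(OC)cc(=O)oc3cc2OC)c1O[Si](C)(C)C | intermediate
18 | methyl 3-(4,7-dimethoxy-5-methyl-2-oxo-2H-chromen-6-yl)-2-hydroxy-4-methoxy-6-methylbenzoate | COC(=O)c1c(C)cc(OC)c(-c2c(C)c3c(OC)cc(=O)oc3cc2OC)c1O | intermediate
19 | methyl 3-(4,7-dimethoxy-5-methyl-2-oxo-2H-chromen-6-yl)-4-methoxy-6-methyl-2-[(triphenylphosphoranylidene)acetoxy]benzoate | COC(=O)c1c(C)cc(OC)c(-c2c(C)c3c(OC)cc(=O)oc3cc2OC)c1OC(=O)C=P(c1ccccc1)(c1ccccc1)c1ccccc1 | intermediate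
20 | 4,4',7,7'-tetramethoxy-5,5'-dimethyl-6,8'-bicoumarin (CNP0271624.0, racemic axis) | COc1cc2oc(=O)cc(OC)c2c(C)c1-c1c(OC)cc(C)c2c(OC)cc(=O)oc12 | target

Total step count: 9. Longest linear sequence: 9 steps (1 to 20).

Steps most likely to fail

Step 8. The orthogonal ring A may shield both faces of the diene. The cycloaddition could then stall while protodesilylation or silyl migration consumes the ketene acetal. The fallback joins the two arenes by cross-coupling and builds the second pyranone classically. It sets out from 6 and comes back to the route at 20. Suzuki–Miyaura coupling of 6 with purchased (2,6-dimethoxy-4-methylphenyl)boronic acid F1 (Pd(OAc)2, SPhos, K3PO4, toluene–water, 100 °C) should give 6-(2,6-dimethoxy-4-methylphenyl)-4,7-dimethoxy-5-methylcoumarin F2, whose new ring is locally symmetric. Friedel–Crafts acetylation (AcCl, TiCl4, CH2Cl2, −10 °C) at either of the equivalent CH positions beside its methyl group should give 6-(3-acetyl-2,6-dimethoxy-4-methylphenyl)-4,7-dimethoxy-5-methylcoumarin F3. Chelation-directed cleavage of the methoxy group next to the acetyl group (BCl3, CH2Cl2, −78 to 0 °C) should give 6-(3-acetyl-2-hydroxy-6-methoxy-4-methylphenyl)-4,7-dimethoxy-5-methylcoumarin F4. Claisen-type carbonylation with lactonisation (NaH, dimethyl carbonate, toluene, reflux, acidic work-up) should give 4'-hydroxy-4,7,7'-trimethoxy-5,5'-dimethyl-6,8'-bicoumarin F5. O-Methylation (Me2SO4, K2CO3, acetone, reflux) should then give 20.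

Step 4. Turnover at the carbon flanked by methyl and methoxy may be slow. Decay of the thermally fragile zinc enolate and hydrodebromination could then win over coupling. The fallback brings in the two carbons with a heat-stable nucleophile and adjusts the oxidation level afterwards. It sets out from 6 and comes back at 9. Stille coupling with allyltributylstannane (Pd(PPh3)4, DMF, 100 °C) should give 6-allyl-4,7-dimethoxy-5-methylcoumarin F6. Lemieux–Johnson cleavage of the terminal alkene (OsO4 2 mol %, NaIO4, 2,6-lutidine, dioxane–water) should give (4,7-dimethoxy-5-methyl-2-oxo-2H-chromen-6-yl)acetaldehyde F7. Pinnick oxidation (NaClO2, NaH2PO4, 2-methylbut-2-ene, t-BuOH–water) should give (4,7-dimethoxy-5-methyl-2-oxo-2H-chromen-6-yl)acetic acid F8. Esterification (MeI, K2CO3, DMF) should give 9.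

Step 9. Addition of the buried, chelated phenol to the ylide may be slow, or the reaction may stall at the acyl ylide stage because the doubly flanked ester carbonyl resists olefination. The fallback replaces the olefination by an enolate condensation. It sets out from 18 and comes back at 20. Acetylation (Ac2O, pyridine, DMAP, CH2Cl2) should give methyl 2-acetoxy-3-(4,7-dimethoxy-5-methyl-2-oxo-2H-chromen-6-yl)-4-methoxy-6-methylbenzoate F9. Intramolecular Claisen condensation of its acetate enolate onto the methyl ester (LiN(iPr)2, 3 equiv, THF, −78 °C to rt, acidic work-up) should give 4'-hydroxy-4,7,7'-trimethoxy-5,5'-dimethyl-6,8'-bicoumarin F5. O-Methylation (Me2SO4, K2CO3, acetone, reflux) should give 20.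

Further compounds
F1 | step 8 | (2,6-dimethoxy-4-methylphenyl)boronic acid (purchased) | COc1cc(C)cc(OC)c1B(O)O
F2 | step 8 | 6-(2,6-dimethoxy-4-methylphenyl)-4,7-dimethoxy-5-methylcoumarin | COc1cc2oc(=O)cc(OC)c2c(C)c1-c1c(OC)cc(C)cc1OC
F3 | step 8 | 6-(3-acetyl-2,6-dimethoxy-4-methylphenyl)-4,7-dimethoxy-5-methylcoumarin | COc1cc2oc(=O)cc(OC)c2c(C)c1-c1c(OC)cc(C)c(C(C)=O)c1OC
F4 | step 8 | 6-(3-acetyl-2-hydroxy-6-methoxy-4-methylphenyl)-4,7-dimethoxy-5-methylcoumarin | COc1cc2oc(=O)cc(OC)c2c(C)c1-c1c(OC)cc(C)c(C(C)=O)c1O
F5 | step 8 | 4'-hydroxy-4,7,7'-trimethoxy-5,5'-dimethyl-6,8'-bicoumarin | COc1cc2oc(=O)cc(OC)c2c(C)c1-c1c(OC)cc(C)c2c(O)cc(=O)oc12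
F6 | step 4 | 6-allyl-4,7-dimethoxy-5-methylcoumarin | C=CCc1c(C)c2c(OC)cc(=O)oc2cc1OC
F7 | step 4 | (4,7-dimethoxy-5-methyl-2-oxo-2H-chromen-6-yl)acetaldehyde | O=CCc1c(C)c2c(OC)cc(=O)oc2cc1OC
F8 | step 4 | (4,7-dimethoxy-5-methyl-2-oxo-2H-chromen-6-yl)acetic acid | OC(=O)Cc1c(C)c2c(OC)cc(=O)oc2cc1OC
F9 | step 9 | methyl 2-acetoxy-3-(4,7-dimethoxy-5-methyl-2-oxo-2H-chromen-6-yl)-4-methoxy-6-methylbenzoate | COC(=O)c1c(C)cc(OC)c(-c2c(C)c3c(OC)cc(=O)oc3cc2OC)c1OC(C)=O
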